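**Plan**

1. Retrosynthetic cuts: in each pyran ring (units U, M, L) the O1–C2 and C3–C4 bonds, then the two interflavan bonds C4U–C8M and C4M–C8L (aryl–carbinol disconnections); every C3–OH is traced back to a C3–Si bond.
2. Enabling feature: in every unit C4 is benzylic to a phloroglucinol A ring that carries O1 on C8a, ortho to C4a, so O1=C8a–C4a=C4 can be unmasked as an o-quinone methide (four atoms). C2–C3, with its 4-oxyphenyl on C2 and a cis oxygen on C3, maps onto a (Z)-β-silyl-4-benzyloxystyrene (two atoms).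
3. Forward order: ring L by annulation of a salicyl alcohol, C–Si oxidation and C4L oxygenation. Then twice the cycle "C8–Li adds to a 2-hydroxy-4,6-bis(benzyloxy)benzaldehyde, the o-hydroxybenzhydrol is annulated with the same vinylsilane, C–Si is oxidised", giving ring M and finally ring U; global hydrogenolysis ends the route.
4. Stereochemistry: C2/C3 cis from the Z alkene (suprafacial addition); C3/C4 cis from endo approach to the quinone methide with its aryl group outside; absolute sense of each ring from a chiral phosphoric acid (TRIP); C–Si to C–OH with retention; C4L by anti addition of BnOH to the C4 cation.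
5. Helpers: silicon steers the regiochemistry (attack at the Si-bearing carbon, charge at C2) and leaves as the C3 hydroxyl; bromine marks C8 for lithiation; benzyl ethers are the only protecting groups.

Key step: step 14

Assumption: the sense of induction of TRIP in this annulation is not known in advance; (R)-TRIP is written for the (2S,3S) rings L and U and (S)-TRIP for the (2R,3R) ring M, and the two are exchanged if step 5 shows the opposite sense.
Notation: U, M, L are the upper, middle and lower (3,4-diol) flavan units; atoms carry flavan numbers plus the unit letter (C4M, C8L); TRIP is 3,3'-bis(2,4,6-triisopropylphenyl)-1,1'-binaphthyl-2,2'-diyl hydrogen phosphate.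

**Route**

Step 1
Reactants: 1 3,5-bis(benzyloxy)phenol
Product: 2 2,4-bis(benzyloxy)-6-hydroxybenzaldehyde
Conditions: (CH2O)n, MgCl2, Et3N, MeCN, reflux; aq HCl work-up
Reagents that add atoms: paraformaldehyde (as formaldehyde), C=O
Why: Magnesium-phenoxide-directed ortho-formylation (Casiraghi–Skattebøl) delivers the formyl group to one of the two equivalent positions ortho to the free OH, so a single product is expected.

Step 2
Reactants: 2 2,4-bis(benzyloxy)-6-hydroxybenzaldehyde
Product: 3 4,6-bis(benzyloxy)-3-bromo-2-hydroxybenzaldehyde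
Conditions: NBS (1.0 equiv), CH2Cl2, −40 → 0 °C
Reagents that add atoms: N-bromosuccinimide, O=C1CCC(=O)N1Br
Why: Electrophilic aromatic bromination should occur at C3, between OH and one OBn, in preference to C5 between two OBn groups, the same steric preference that directs halogenation of 5,7-dialkoxyflavans to C8 and of 2-hydroxy-4,6-dialkoxyaryl ketones to the position ortho to OH.

Step 3
Reactants: 4 1-(benzyloxy)-4-ethynylbenzene
Product: 5 (Z)-benzyl{2-[4-(benzyloxy)phenyl]ethenyl}dimethylsilane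
Conditions: BnMe2SiH, [RuCl2(p-cymene)]2 (cat.), CH2Cl2, 40 °C
Reagents that add atoms: benzyldimethylsilane, C[SiH](C)Cc1ccccc1
Why: Ruthenium-catalysed trans-hydrosilylation of a terminal arylalkyne places silicon on the terminal carbon and sets the Z double bond by anti addition of Si–H.

Step 4
Reactants: 3 4,6-bis(benzyloxy)-3-bromo-2-hydroxybenzaldehyde
Product: 6 3,5-bis(benzyloxy)-2-bromo-6-(hydroxymethyl)phenol
Conditions: NaBH4, THF–MeOH, 0 °C; used at once
Reagents that add atoms: none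
Why: Borohydride reduction of the aldehyde gives the salicyl alcohol that serves as the o-quinone methide precursor.

Step 5
Reactants: 6 3,5-bis(benzyloxy)-2-bromo-6-(hydroxymethyl)phenol; 5 (Z)-benzyl{2-[4-(benzyloxy)phenyl]ethenyl}dimethylsilane
Product: 8 (2S,3S)-3-[benzyl(dimethyl)silyl]-5,7-bis(benzyloxy)-2-[4-(benzyloxy)phenyl]-8-bromochroman, via lower-ring o-quinone methide 7 (not isolated)
Conditions: (R)-TRIP (10 mol %), 5 (2 equiv), 5 Å MS, toluene, −20 °C → rt
Reagents that add atoms: none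
Why: Proposed new method: acid-promoted loss of water from 6 gives o-quinone methide 7, which should undergo an inverse-demand oxa-[4+2] with 5 in which the silicon-bearing carbon bonds to the methide carbon because the charge developing at C2 is stabilised by the 4-benzyloxyphenyl group and by the β-C–Si bond, the Z geometry is transferred suprafacially to give the 2,3-cis ring, and the TRIP phosphate bound to the quinone methide selects the alkene face to set (2S,3S); the closest known reaction type is the chiral-phosphoric-acid-catalysed [4+2] of in situ o-quinone methides with electron-rich styrenes and vinyl sulfides.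

Step 6
Reactants: 8 (2S,3S)-3-[benzyl(dimethyl)silyl]-5,7-bis(benzyloxy)-2-[4-(benzyloxy)phenyl]-8-bromochroman
Product: 10 (2S,3S)-5,7-bis(benzyloxy)-2-[4-(benzyloxy)phenyl]-8-bromochroman-3-ol, via ring-L silanol 9 (not isolated)
Conditions: TBAF, THF, 0 °C → rt; then KHCO3, 30% H2O2, MeOH–THF, 40 °C
Reagents that add atoms: hydrogen peroxide, OO; water, O (silanol oxygen of 9)
Why: Tamao–Fleming oxidation in its benzyldimethylsilyl variant: fluoride cleaves the Si–CH2Ph bond and peroxide rearrangement of the silanol moves C3 from silicon to oxygen with retention, so the 2,3-cis relation is kept; the axial C3–Si bond is not antiperiplanar to C2–O1, which disfavours Peterson-type ring opening.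

Step 7
Reactants: 10 (2S,3S)-5,7-bis(benzyloxy)-2-[4-(benzyloxy)phenyl]-8-bromochroman-3-ol
Product: 11 (2S,3S,4R)-4,5,7-tris(benzyloxy)-2-[4-(benzyloxy)phenyl]-8-bromochroman-3-ol
Conditions: DDQ (2 equiv), BnOH (5 equiv), CH2Cl2, rt
Reagents that add atoms: benzyl alcohol, OCc1ccccc1
Why: DDQ-mediated benzylic oxidation at C4 (hydride abstraction to the A-ring-stabilised cation, capture by the alcohol) is the standard 4-alkoxylation of benzylated flavan-3-ols, and the alcohol adds anti to the axial 3-OH to set the 3,4-trans (4R) centre.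

Step 8
Reactants: 11 (2S,3S,4R)-4,5,7-tris(benzyloxy)-2-[4-(benzyloxy)phenyl]-8-bromochroman-3-ol
Product: 12 (2S,3S,4R)-3,4,5,7-tetrakis(benzyloxy)-2-[4-(benzyloxy)phenyl]-8-bromochroman
Conditions: NaH, BnBr, Bu4NI (cat.), DMF, 0 °C → rt
Reagents that add atoms: benzyl bromide, BrCc1ccccc1
Why: Williamson etherification of the secondary 3-OH; no stereocentre is involved.

Step 9
Reactants: 12 (2S,3S,4R)-3,4,5,7-tetrakis(benzyloxy)-2-[4-(benzyloxy)phenyl]-8-bromochroman; 3 4,6-bis(benzyloxy)-3-bromo-2-hydroxybenzaldehyde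
Product: 15 L-unit o-hydroxybenzhydrol (C8L–CH(OH)–aryl; both carbinol epimers), via unit-L aryllithium 13 (not isolated), via sodium phenolate 14 (not isolated)
Conditions: 12, n-BuLi, THF, −78 °C; separately 3, NaH, THF, 0 °C; phenolate solution added at −78 °C, then → −20 °C; H2O
Reagents that add atoms: none
Why: Bromine–lithium exchange at C8L followed by 1,2-addition of the aryllithium to the aldehyde, whose phenol is masked as its sodium salt (too electron-rich for competing Br–Li exchange); the carbinol centre forms as both epimers, which is of no consequence because it becomes sp2 in step 10.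

Step 10
Reactants: 15 L-unit o-hydroxybenzhydrol; 5 (Z)-benzyl{2-[4-(benzyloxy)phenyl]ethenyl}dimethylsilane
Product: 17 M–L dimer silane (ring M all-cis: 2R,3R; 3M-SiMe2Bn; 8M-Br), via middle-ring o-quinone methide 16 (not isolated)
Conditions: (S)-TRIP (10 mol %), 5 (2 equiv), 5 Å MS, toluene, −20 °C → rt
Reagents that add atoms: none
Why: Proposed new method: same mechanism as step 5, now on the aryl-substituted quinone methide 16 formed by ionisation of the doubly benzylic carbinol, where endo approach of the Z alkene to the isomer holding the C8L aryl in the outside position should place C4M cis to C3M and C3M cis to C2M, and (S)-TRIP selects the face that gives the (2R,3R) all-cis ring M; the closest known reaction type is the chiral-phosphoric-acid-catalysed [4+2] of aryl-substituted o-quinone methides (from o-hydroxybenzhydrols) with electron-rich styrenes.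

Step 11
Reactants: 17 M–L dimer silane
Product: 19 M–L dimer alcohol (3M-OH; 8M-Br), via ring-M silanol 18 (not isolated)
Conditions: TBAF, THF, 0 °C → rt; then KHCO3, 30% H2O2, MeOH–THF, 40 °C
Reagents that add atoms: hydrogen peroxide, OO; water, O (silanol oxygen of 18)
Why: Tamao–Fleming oxidation with retention at C3M, as in step 6, converts the axial C–Si bond of the all-cis ring into the axial 3M-OH.

Step 12
Reactants: 19 M–L dimer alcohol
Product: 20 M–L dimer benzyl ether (3M-OBn; 8M-Br)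
Conditions: NaH, BnBr, Bu4NI (cat.), DMF, 0 °C → rt
Reagents that add atoms: benzyl bromide, BrCc1ccccc1
Why: Williamson etherification removes the only acidic proton before the lithiation of step 13; no stereocentre is involved.

Step 13
Reactants: 20 M–L dimer benzyl ether; 2 2,4-bis(benzyloxy)-6-hydroxybenzaldehyde
Product: 23 dimer o-hydroxybenzhydrol (C8M–CH(OH)–aryl; both carbinol epimers), via dimer aryllithium 21 (not isolated), via sodium phenolate 22 (not isolated)
Conditions: 20, n-BuLi, THF, −78 °C; separately 2, NaH, THF, 0 °C; phenolate solution added at −78 °C, then → −20 °C; H2O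
Reagents that add atoms: none
Why: Bromine–lithium exchange at C8M and 1,2-addition of the aryllithium to the aldehyde, as in step 9, joins the future C4U to C8M; the carbinol epimers converge in step 14.

Step 14
Reactants: 23 dimer o-hydroxybenzhydrol; 5 (Z)-benzyl{2-[4-(benzyloxy)phenyl]ethenyl}dimethylsilane
Product: 25 U–M–L trimer silane (ring U all-cis: 2S,3S,4R; 3U-SiMe2Bn), via upper-ring o-quinone methide 24 (not isolated)
Conditions: (R)-TRIP (10 mol %), 5 (2–3 equiv), 5 Å MS, toluene, −20 °C → rt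
Reagents that add atoms: none
Why: Proposed new method: The phosphoric acid ionises the doubly benzylic, tetra-ortho-oxygenated carbinol of 23 with help of the free ortho-OH to the hydrogen-bonded o-quinone methide 24 (O1=C8a–C4a=C4 of ring U), which is trapped by vinylsilane 5 in an inverse-electron-demand oxa-[4+2] cycloaddition that is concerted but asynchronous, C3–C4 forming ahead of O1–C2; the closest known reaction type is the chiral-phosphoric-acid-catalysed [4+2] of in situ o-quinone methides with electron-rich styrenes and vinyl sulfides, which has not been shown with β-silylstyrenes. The one ring closed is pyran ring U, by intermolecular two-bond [4+2] closure; in the stepwise limit the quinone methide oxygen closes 6-exo on the C2 benzylic cation. Regioselectivity, which decides between a flavan and an isoflavan, is secured twice by the substrates: attack at the silicon-bearing carbon puts the positive charge on C2, where both the 4-benzyloxyphenyl group and the β-C–Si bond stabilise it. C2U and C3U should come out cis because the Z geometry of the alkene is transferred suprafacially (a β-silyl cation is captured anti to silicon after least-motion rotation, which gives the same result). C4U should come out cis to C3U because the quinone methide isomer with the bulky C8M aryl in the outside position, the only one that keeps it off the forming O1–C2 bond, is approached in the endo mode known for styrenes (the 2,4-cis preference). Which face of 24 reacts, and hence the (2S,3S,4R) ring on the (2R,3R) unit M, is set by the (R)-TRIP phosphate bound to the quinone methide, since the resident stereocentres are remote, and chemoselectivity over the 4L benzyl ether rests on the far easier ionisation of the o-hydroxybenzhydrol.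

Step 15
Reactants: 25 U–M–L trimer silane
Product: 27 dodeca-O-benzyl trimer alcohol (3U-OH), via ring-U silanol 26 (not isolated)
Conditions: TBAF, THF, 0 °C → rt; then KHCO3, 30% H2O2, MeOH–THF, 40 °C
Reagents that add atoms: hydrogen peroxide, OO; water, O (silanol oxygen of 26)
Why: Tamao–Fleming oxidation with retention at C3U, as in steps 6 and 11, turns the masked hydroxyl into the axial 3U-OH of the all-cis ring.

Step 16
Reactants: 27 dodeca-O-benzyl trimer alcohol
Product: 28 CNP0159291.1 (target)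
Conditions: H2 (1 atm), Pd(OH)2/C, NaHCO3 (solid), THF–MeOH, rt; filtration, Sephadex LH-20
Reagents that add atoms: none
Why: Palladium-catalysed hydrogenolysis of the twelve O-benzyl groups under neutral, buffered conditions, under which O–CH2Ph bonds should cleave much faster than the secondary C4L–O bond or the interflavan C–C bonds; no stereocentre is touched.

**Compound list**

1 | 3,5-bis(benzyloxy)phenol | Oc1cc(OCc2ccccc2)cc(OCc2ccccc2)c1 | starting material
2 | 2,4-bis(benzyloxy)-6-hydroxybenzaldehyde | O=Cc1c(O)cc(OCc2ccccc2)cc1OCc1ccccc1 | intermediate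
3 | 4,6-bis(benzyloxy)-3-bromo-2-hydroxybenzaldehyde | O=Cc1c(O)c(Br)c(OCc2ccccc2)cc1OCc1ccccc1 | intermediate
4 | 1-(benzyloxy)-4-ethynylbenzene | C#Cc1ccc(OCc2ccccc2)cc1 | starting material
5 | (Z)-benzyl{2-[4-(benzyloxy)phenyl]ethenyl}dimethylsilane | C(/[Si](C)(C)Cc1ccccc1)=C/c1ccc(OCc2ccccc2)cc1 | intermediate
6 | 3,5-bis(benzyloxy)-2-bromo-6-(hydroxymethyl)phenol | OCc1c(O)c(Br)c(OCc2ccccc2)cc1OCc1ccccc1 | intermediate
7 | 3,5-bis(benzyloxy)-2-bromo-6-methylidenecyclohexa-2,4-dien-1-one (lower-ring o-quinone methide) | C=C1C(=O)C(Br)=C(OCc2ccccc2)C=C1OCc1ccccc1 | intermediate (not isolated)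
8 | (2S,3S)-3-[benzyl(dimethyl)silyl]-5,7-bis(benzyloxy)-2-[4-(benzyloxy)phenyl]-8-bromochroman (2,3-cis) | Brc1c(OCc2ccccc2)cc(OCc2ccccc2)c2c1O[C@@H](c1ccc(OCc3ccccc3)cc1)[C@@H]([Si](C)(C)Cc1ccccc1)C2 | intermediate
9 | (2S,3S)-5,7-bis(benzyloxy)-2-[4-(benzyloxy)phenyl]-8-bromo-3-[hydroxy(dimethyl)silyl]chroman | Brc1c(OCc2ccccc2)cc(OCc2ccccc2)c2c1O[C@@H](c1ccc(OCc3ccccc3)cc1)[C@@H]([Si](C)(C)O)C2 | intermediate (not isolated)
10 | (2S,3S)-5,7-bis(benzyloxy)-2-[4-(benzyloxy)phenyl]-8-bromochroman-3-ol (8-bromo-5,7,4'-tri-O-benzyl-ent-epiafzelechin) | Brc1c(OCc2ccccc2)cc(OCc2ccccc2)c2c1O[C@@H](c1ccc(OCc3ccccc3)cc1)[C@@H](O)C2 | intermediate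
11 | (2S,3S,4R)-4,5,7-tris(benzyloxy)-2-[4-(benzyloxy)phenyl]-8-bromochroman-3-ol (2,3-cis-3,4-trans) | Brc1c(OCc2ccccc2)cc(OCc2ccccc2)c2c1O[C@@H](c1ccc(OCc3ccccc3)cc1)[C@@H](O)[C@@H]2OCc1ccccc1 | intermediate
12 | (2S,3S,4R)-3,4,5,7-tetrakis(benzyloxy)-2-[4-(benzyloxy)phenyl]-8-bromochroman | Brc1c(OCc2ccccc2)cc(OCc2ccccc2)c2c1O[C@@H](c1ccc(OCc3ccccc3)cc1)[C@@H](OCc1ccccc1)[C@@H]2OCc1ccccc1 | intermediate
13 | 8-lithio analogue of 12 (unit-L aryllithium) | [Li]c1c(OCc2ccccc2)cc(OCc2ccccc2)c2c1O[C@@H](c1ccc(OCc3ccccc3)cc1)[C@@H](OCc1ccccc1)[C@@H]2OCc1ccccc1 | intermediate (not isolated)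
14 | sodium 3,5-bis(benzyloxy)-2-bromo-6-formylphenolate | [Na+].[O-]c1c(Br)c(OCc2ccccc2)cc(OCc2ccccc2)c1C=O | intermediate (not isolated)
15 | [4,6-bis(benzyloxy)-3-bromo-2-hydroxyphenyl][(2S,3S,4R)-3,4,5,7-tetrakis(benzyloxy)-2-(4-benzyloxyphenyl)chroman-8-yl]methanol, both carbinol epimers | OC(c1c(O)c(Br)c(OCc2ccccc2)cc1OCc1ccccc1)c1c(OCc2ccccc2)cc(OCc2ccccc2)c2c1O[C@@H](c1ccc(OCc3ccccc3)cc1)[C@@H](OCc1ccccc1)[C@@H]2OCc1ccccc1 | intermediate
16 | middle-ring o-quinone methide: 3,5-bis(benzyloxy)-2-bromocyclohexa-2,4-dien-1-one carrying at C6 the exocyclic =CH–(chroman-8-yl of unit L) group | O=C1C(Br)=C(OCc2ccccc2)C=C(OCc2ccccc2)C1=Cc1c(OCc2ccccc2)cc(OCc2ccccc2)c2c1O[C@@H](c1ccc(OCc3ccccc3)cc1)[C@@H](OCc1ccccc1)[C@@H]2OCc1ccccc1 | intermediate (not isolated)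
17 | M–L dimer silane: (2R,3R)-3-[benzyl(dimethyl)silyl]-5,7-bis(benzyloxy)-2-[4-(benzyloxy)phenyl]-8-bromochroman (unit M) bearing at C4M, cis to the C2M aryl and C3M silyl groups (all-cis ring), the (2S,3S,4R)-3,4,5,7-tetrakis(benzyloxy)-2-(4-benzyloxyphenyl)chroman-8-yl group (unit L) | O(Cc5ccccc5)c1ccc([C@H]2Oc3c(c(OCc5ccccc5)cc(OCc5ccccc5)c3Br)[C@@H](c3c(OCc5ccccc5)cc(OCc5ccccc5)c4c3O[C@@H](c3ccc(OCc5ccccc5)cc3)[C@@H](OCc5ccccc5)[C@@H]4OCc5ccccc5)[C@H]2[Si](C)(C)Cc5ccccc5)cc1 | intermediate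
18 | ring-M silanol: 17 with 3M-SiMe2OH in place of 3M-SiMe2Bn | O(Cc5ccccc5)c1ccc([C@H]2Oc3c(c(OCc5ccccc5)cc(OCc5ccccc5)c3Br)[C@@H](c3c(OCc5ccccc5)cc(OCc5ccccc5)c4c3O[C@@H](c3ccc(OCc5ccccc5)cc3)[C@@H](OCc5ccccc5)[C@@H]4OCc5ccccc5)[C@H]2[Si](C)(C)O)cc1 | intermediate (not isolated)
19 | M–L dimer alcohol: 17 with 3M-OH (2R,3R; all-cis ring M) in place of the silyl group | O(Cc5ccccc5)c1ccc([C@H]2Oc3c(c(OCc5ccccc5)cc(OCc5ccccc5)c3Br)[C@@H](c3c(OCc5ccccc5)cc(OCc5ccccc5)c4c3O[C@@H](c3ccc(OCc5ccccc5)cc3)[C@@H](OCc5ccccc5)[C@@H]4OCc5ccccc5)[C@H]2O)cc1 | intermediate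
20 | M–L dimer benzyl ether: 19 with 3M-OBn; 8M-bromo | O(Cc5ccccc5)c1ccc([C@H]2Oc3c(c(OCc5ccccc5)cc(OCc5ccccc5)c3Br)[C@@H](c3c(OCc5ccccc5)cc(OCc5ccccc5)c4c3O[C@@H](c3ccc(OCc5ccccc5)cc3)[C@@H](OCc5ccccc5)[C@@H]4OCc5ccccc5)[C@H]2OCc5ccccc5)cc1 | intermediate
21 | dimer aryllithium: 20 with Li in place of Br at C8M | O(Cc5ccccc5)c1ccc([C@H]2Oc3c(c(OCc5ccccc5)cc(OCc5ccccc5)c3[Li])[C@@H](c3c(OCc5ccccc5)cc(OCc5ccccc5)c4c3O[C@@H](c3ccc(OCc5ccccc5)cc3)[C@@H](OCc5ccccc5)[C@@H]4OCc5ccccc5)[C@H]2OCc5ccccc5)cc1 | intermediate (not isolated)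
22 | sodium 3,5-bis(benzyloxy)-2-formylphenolate | [Na+].[O-]c1cc(OCc2ccccc2)cc(OCc2ccccc2)c1C=O | intermediate (not isolated)
23 | dimer o-hydroxybenzhydrol: 20 with CH(OH)[2,4-bis(benzyloxy)-6-hydroxyphenyl] in place of Br at C8M, both carbinol epimers | O(Cc5ccccc5)c1ccc([C@H]2Oc3c(c(OCc5ccccc5)cc(OCc5ccccc5)c3C(O)c3c(O)cc(OCc5ccccc5)cc3OCc5ccccc5)[C@@H](c3c(OCc5ccccc5)cc(OCc5ccccc5)c4c3O[C@@H](c3ccc(OCc5ccccc5)cc3)[C@@H](OCc5ccccc5)[C@@H]4OCc5ccccc5)[C@H]2OCc5ccccc5)cc1 | intermediate
24 | upper-ring o-quinone methide: 3,5-bis(benzyloxy)cyclohexa-2,4-dien-1-one carrying at C6 the exocyclic =CH–(C8M of the dimer) group | O(Cc5ccccc5)c1ccc([C@H]2Oc3c(c(OCc5ccccc5)cc(OCc5ccccc5)c3C=C3C(=O)C=C(OCc5ccccc5)C=C3OCc5ccccc5)[C@@H](c3c(OCc5ccccc5)cc(OCc5ccccc5)c4c3O[C@@H](c3ccc(OCc5ccccc5)cc3)[C@@H](OCc5ccccc5)[C@@H]4OCc5ccccc5)[C@H]2OCc5ccccc5)cc1 | intermediate (not isolated)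
25 | U–M–L trimer silane: unit U is (2S,3S,4R)-3-[benzyl(dimethyl)silyl]-5,7-bis(benzyloxy)-2-[4-(benzyloxy)phenyl]chroman-4-yl (all-cis), bonded through C4U to C8M of the debrominated dimer 20 | O(Cc5ccccc5)c1ccc([C@H]2Oc3c(c(OCc5ccccc5)cc(OCc5ccccc5)c3[C@H]3c4c(OCc5ccccc5)cc(OCc5ccccc5)cc4O[C@@H](c4ccc(OCc5ccccc5)cc4)[C@H]3[Si](C)(C)Cc5ccccc5)[C@@H](c3c(OCc5ccccc5)cc(OCc5ccccc5)c4c3O[C@@H](c3ccc(OCc5ccccc5)cc3)[C@@H](OCc5ccccc5)[C@@H]4OCc5ccccc5)[C@H]2OCc5ccccc5)cc1 | intermediate
26 | ring-U silanol: 25 with 3U-SiMe2OH in place of 3U-SiMe2Bn | O(Cc5ccccc5)c1ccc([C@H]2Oc3c(c(OCc5ccccc5)cc(OCc5ccccc5)c3[C@H]3c4c(OCc5ccccc5)cc(OCc5ccccc5)cc4O[C@@H](c4ccc(OCc5ccccc5)cc4)[C@H]3[Si](C)(C)O)[C@@H](c3c(OCc5ccccc5)cc(OCc5ccccc5)c4c3O[C@@H](c3ccc(OCc5ccccc5)cc3)[C@@H](OCc5ccccc5)[C@@H]4OCc5ccccc5)[C@H]2OCc5ccccc5)cc1 | intermediate (not isolated)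
27 | dodeca-O-benzyl trimer alcohol: 25 with 3U-OH (2S,3S,4R; all-cis ring U) in place of the silyl group; all nine phenols, 3M-OH, 3L-OH and 4L-OH benzylated | O(Cc5ccccc5)c1ccc([C@H]2Oc3c(c(OCc5ccccc5)cc(OCc5ccccc5)c3[C@H]3c4c(OCc5ccccc5)cc(OCc5ccccc5)cc4O[C@@H](c4ccc(OCc5ccccc5)cc4)[C@H]3O)[C@@H](c3c(OCc5ccccc5)cc(OCc5ccccc5)c4c3O[C@@H](c3ccc(OCc5ccccc5)cc3)[C@@H](OCc5ccccc5)[C@@H]4OCc5ccccc5)[C@H]2OCc5ccccc5)cc1 | intermediate
28 | CNP0159291.1: unit U (2S,3S,4R) 2,3-cis-3,4-cis, linked C4U–C8M to unit M (2R,3R,4S) 2,3-cis-3,4-cis, linked C4M–C8L to unit L (2S,3S,4R) 2,3-cis-3,4-trans flavan-3,4-diol; each unit 5,7-dihydroxy with a 4-hydroxyphenyl group at C2 | Oc1ccc([C@H]2Oc3c(c(O)cc(O)c3[C@H]3c4c(O)cc(O)cc4O[C@@H](c4ccc(O)cc4)[C@H]3O)[C@@H](c3c(O)cc(O)c4c3O[C@@H](c3ccc(O)cc3)[C@@H](O)[C@@H]4O)[C@H]2O)cc1 | target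

**Step count and risks**

Total step count: 16. Longest linear sequence: 15 steps (1 → 2 → 3 → 6 → 8 → 10 → 11 → 12 → 15 → 17 → 19 → 20 → 23 → 25 → 27 → 28; step 3 is the side branch to 5).

The three steps most likely to fail all carry the label; the fallbacks use known reaction types.

Step 14. What may go wrong: after C3–C4 bond formation the β-silyl benzylic cation may lose silicon instead of closing on oxygen (net alkenylation of the quinone methide); the alkene may approach exo, giving a 3,4-trans ring; or the catalyst may fail to control the face of the quinone methide, whose own bias is weak. The fallback sets out from 23, together with alkyne 4, and comes back to the route at 27. Acid-catalysed annulation of the quinone methide from 23 with arylalkyne 4 (diphenyl phosphate or (R)-TRIP, toluene; a known 4H-chromene synthesis from o-hydroxybenzhydrols) should give the trimer with ring U as a 2-aryl-4H-chromene F1, in which only C4U is set (its epimers are diastereomers and separable). Hydroboration–oxidation (BH3·SMe2; NaBO3), which adds anti to the C4U aryl group, should give the 2,3-trans-3,4-trans trimer alcohol F2. Dess–Martin oxidation to the ring-U flavan-3-one trimer F3 and L-Selectride reduction, the known inversion of 2,3-trans to 2,3-cis flavan-3-ols, with hydride arriving anti to both aryl groups, should then give 27.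

Step 10. What may go wrong: the same three processes as in step 14, plus a mismatch between the catalyst and the chiral L unit. The fallback sets out from 15, together with alkyne 4, and comes back at 19. Acid-catalysed annulation of the quinone methide from 15 with 4 should give the dimer with ring M as an 8-bromo-2-aryl-4H-chromene F4 (C4M epimers separable). Hydroboration–oxidation anti to the C4M aryl group should give the 2,3-trans-3,4-trans dimer alcohol F5. Dess–Martin oxidation to the ring-M flavan-3-one dimer F6 and L-Selectride reduction should give the all-cis alcohol 19.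

Step 5. What may go wrong: the unsubstituted quinone methide 7 may oligomerise faster than it is trapped, and face selection on the alkene by the catalyst may be insufficient because the quinone methide has no prochiral carbon. The fallback sets out from 6, together with alkyne 4, and comes back at 10. Acid-catalysed or thermal annulation of the quinone methide from 6 with 4 should give 5,7-bis(benzyloxy)-2-[4-(benzyloxy)phenyl]-8-bromo-4H-chromene F7. Asymmetric hydroboration–oxidation with the enantiomer of monoisopinocampheylborane that delivers the (2S,3R) product should give the 2,3-trans alcohol (2S,3R)-5,7-bis(benzyloxy)-2-[4-(benzyloxy)phenyl]-8-bromochroman-3-ol F8 (enrichment by crystallisation if needed). Dess–Martin oxidation to (2S)-5,7-bis(benzyloxy)-2-[4-(benzyloxy)phenyl]-8-bromochroman-3-one F9 and L-Selectride reduction should give the 2,3-cis alcohol 10.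

Further compounds
F1 | step 14 | trimer with ring U as 2-aryl-4H-chromene (C2U=C3U; C4U as in 27; no oxygen at C3U) | O(Cc5ccccc5)c1ccc([C@H]2Oc3c(c(OCc5ccccc5)cc(OCc5ccccc5)c3[C@H]3c4c(OCc5ccccc5)cc(OCc5ccccc5)cc4OC(c4ccc(OCc5ccccc5)cc4)=C3)[C@@H](c3c(OCc5ccccc5)cc(OCc5ccccc5)c4c3O[C@@H](c3ccc(OCc5ccccc5)cc3)[C@@H](OCc5ccccc5)[C@@H]4OCc5ccccc5)[C@H]2OCc5ccccc5)cc1
F2 | step 14 | C3U epimer of 27 (ring U 2,3-trans-3,4-trans, 2,4-cis) | O(Cc5ccccc5)c1ccc([C@H]2Oc3c(c(OCc5ccccc5)cc(OCc5ccccc5)c3[C@H]3c4c(OCc5ccccc5)cc(OCc5ccccc5)cc4O[C@@H](c4ccc(OCc5ccccc5)cc4)[C@@H]3O)[C@@H](c3c(OCc5ccccc5)cc(OCc5ccccc5)c4c3O[C@@H](c3ccc(OCc5ccccc5)cc3)[C@@H](OCc5ccccc5)[C@@H]4OCc5ccccc5)[C@H]2OCc5ccccc5)cc1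
F3 | step 14 | trimer with ring U as flavan-3-one (C3U=O; C2U and C4U as in 27) | O(Cc5ccccc5)c1ccc([C@H]2Oc3c(c(OCc5ccccc5)cc(OCc5ccccc5)c3[C@H]3c4c(OCc5ccccc5)cc(OCc5ccccc5)cc4O[C@@H](c4ccc(OCc5ccccc5)cc4)C3=O)[C@@H](c3c(OCc5ccccc5)cc(OCc5ccccc5)c4c3O[C@@H](c3ccc(OCc5ccccc5)cc3)[C@@H](OCc5ccccc5)[C@@H]4OCc5ccccc5)[C@H]2OCc5ccccc5)cc1
F4 | step 10 | dimer with ring M as 8-bromo-2-aryl-4H-chromene (C2M=C3M; C4M as in 19) | O(Cc5ccccc5)c1ccc(C2=C[C@H](c3c(OCc5ccccc5)cc(OCc5ccccc5)c4c3O[C@@H](c3ccc(OCc5ccccc5)cc3)[C@@H](OCc5ccccc5)[C@@H]4OCc5ccccc5)c3c(OCc5ccccc5)cc(OCc5ccccc5)c(Br)c3O2)cc1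
F5 | step 10 | C3M epimer of 19 (ring M 2,3-trans-3,4-trans, 2,4-cis) | O(Cc5ccccc5)c1ccc([C@H]2Oc3c(c(OCc5ccccc5)cc(OCc5ccccc5)c3Br)[C@@H](c3c(OCc5ccccc5)cc(OCc5ccccc5)c4c3O[C@@H](c3ccc(OCc5ccccc5)cc3)[C@@H](OCc5ccccc5)[C@@H]4OCc5ccccc5)[C@@H]2O)cc1
F6 | step 10 | dimer with ring M as flavan-3-one (C3M=O; C2M and C4M as in 19) | O(Cc5ccccc5)c1ccc([C@H]2Oc3c(c(OCc5ccccc5)cc(OCc5ccccc5)c3Br)[C@@H](c3c(OCc5ccccc5)cc(OCc5ccccc5)c4c3O[C@@H](c3ccc(OCc5ccccc5)cc3)[C@@H](OCc5ccccc5)[C@@H]4OCc5ccccc5)C2=O)cc1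
F7 | step 5 | 5,7-bis(benzyloxy)-2-[4-(benzyloxy)phenyl]-8-bromo-4H-chromene | Brc1c(OCc2ccccc2)cc(OCc2ccccc2)c2c1OC(c1ccc(OCc3ccccc3)cc1)=CC2
F8 | step 5 | (2S,3R)-5,7-bis(benzyloxy)-2-[4-(benzyloxy)phenyl]-8-bromochroman-3-ol (2,3-trans) | Brc1c(OCc2ccccc2)cc(OCc2ccccc2)c2c1O[C@@H](c1ccc(OCc3ccccc3)cc1)[C@H](O)C2
F9 | step 5 | (2S)-5,7-bis(benzyloxy)-2-[4-(benzyloxy)phenyl]-8-bromochroman-3-one | Brc1c(OCc2ccccc2)cc(OCc2ccccc2)c2c1O[C@@H](c1ccc(OCc3ccccc3)cc1)C(=O)C2
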